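Ring A is a 2,6,6-trimethylcyclohexene (C1 carries the side chain, C2 the methyl, C6 the gem-dimethyl pair); its tetrasubstituted C1=C2 bond, flanked by the allylic CH2 (C3) and the quaternary C6, is read as a Diels–Alder retron. A Lewis-acid-promoted [4+2] addition of acrolein, serving as an ethylene equivalent, to an isopropenyl–isopropylidene diene forms the C3–C4 and C5–C6 bonds, the quaternary carbon and the ring alkene in one operation; the formyl group is then excised. The diene arises from an ene reaction of tetramethylallene. The chroman stereocentre comes from methyl (R)-2-methylglycidate, and the (E,E)-diene from alkyne carboalumination and Negishi coupling with a chromanyl vinyl iodide.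

Key step: step 2

Remark: C2 of the chroman is R and both side-chain double bonds are E; tetramethylallene and methyl (R)-2-methyloxirane-2-carboxylate are taken as commercial; adduct 5 is carried as a racemate because its only stereocentre is erased in step 3.

Step 1
Reactants: 1 2,4-dimethylpenta-2,3-diene (tetramethylallene); 2 but-3-en-2-one (methyl vinyl ketone)
Product: 3 6-methyl-5-(propan-2-ylidene)hept-6-en-2-one
Conditions: 1 (2 equiv), Me2AlCl (1.0 equiv), CH2Cl2, –78 → –20 °C
Reagents that add atoms: none
Why: Lewis-acid-promoted ene reaction in which the Me2AlCl-activated enone bonds through its β-carbon to the central allene carbon while a methyl hydrogen passes to the α-carbon, which can give only this 3-substituted 2,4-dimethylpenta-1,3-diene because the four methyl groups are equivalent, the excess of the more nucleophilic allene protecting the product diene from a second enone; no stereocentre is formed.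

Step 2
Reactants: 3 6-methyl-5-(propan-2-ylidene)hept-6-en-2-one; 4 prop-2-enal (acrolein)
Product: 5 (±)-2,2,4-trimethyl-3-(3-oxobutyl)cyclohex-3-ene-1-carbaldehyde
Conditions: 4 (3 equiv), Me2AlCl (1.5 equiv), CH2Cl2, –78 → –40 °C
Reagents that add atoms: none
Why: Me2AlCl-complexed acrolein and the s-cis conformer of the 1,1,2,3-tetrasubstituted diene of 3 should combine in a concerted but strongly asynchronous [4+2] cycloaddition (Lewis-acid-promoted Diels–Alder reaction), the β-carbon of acrolein bonding first to the unsubstituted CH2 terminus and the α-carbon then closing onto the isopropylidene carbon, so that both new σ-bonds, the quaternary CMe2 centre and the tetrasubstituted ring alkene arise together. The closest known reactions are Lewis-acid-promoted Diels–Alder additions of enals and enones to cis-substituted dienes of the 2,4-dimethylpenta-1,3-diene family, including intramolecular closures of this same isopropenyl–isopropylidene diene onto enones to build the trimethylcyclohexene ring of taxanes. Ring A is closed as a six-membered carbocycle by intermolecular [4π+2π] cycloaddition, four ring atoms coming from the diene and two from the dienophile, without a tether. The only new stereocentre, the formyl-bearing carbon, is formed as a racemate without control because it becomes CH2 in step 3, and for the same reason the regiochemistry (formyl next to CMe2 expected) and the endo/exo orientation are immaterial. The step needs chemoselectivity for cycloaddition over conjugate ene reaction, closure through the enolate oxygen and Prins-type attack of the diene on its own ketone; this is secured by the far higher electrophilicity of the Me2AlCl–enal complex at –78 °C, by Me2AlCl being too weak an acid to drive ketone–alkene closure while it scavenges protons, and by the fact that the only [1,5]-hydrogen shift open to the diene is degenerate.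

Step 3
Reactants: 5 (±)-2,2,4-trimethyl-3-(3-oxobutyl)cyclohex-3-ene-1-carbaldehyde
Product: 6 4-(2,6,6-trimethylcyclohex-1-en-1-yl)butan-2-one (dihydro-β-ionone)
Conditions: RhCl(PPh3)3 (1.05 equiv), PhCN, 130 °C
Reagents that add atoms: none
Why: Tsuji–Wilkinson decarbonylation (oxidative addition of the formyl C–H bond, CO de-insertion and C–H reductive elimination) replaces CHO by H and erases the stereocentre, while the ketone is inert and the tetrasubstituted ring alkene is too hindered for hydroacylation.

Step 4
Reactants: 6 4-(2,6,6-trimethylcyclohex-1-en-1-yl)butan-2-one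
Product: 9 2-(but-3-yn-1-yl)-1,3,3-trimethylcyclohex-1-ene, via lithium enolate 7 (not isolated), via enol diethyl phosphate 8 (not isolated)
Conditions: LiN(i-Pr)2 (1.1 equiv), THF, –78 °C; ClP(O)(OEt)2, –78 °C → rt; then LiN(i-Pr)2 (2.3 equiv), THF, –78 °C → rt; H2O
Reagents that add atoms: none
Why: Kinetic deprotonation of the methyl ketone at CH3, O-phosphorylation and base-induced β-elimination of diethyl phosphate from the terminal enol phosphate is the established one-pot conversion of methyl ketones into terminal alkynes, and the tetrasubstituted ring alkene is inert to the base.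

Step 5
Reactants: 10 4-bromo-3-methylphenol
Product: 11 (4-bromo-3-methylphenoxy)triisopropylsilane
Conditions: i-Pr3SiCl (1.1 equiv), imidazole (2 equiv), DMF, rt
Reagents that add atoms: chlorotriisopropylsilane, CC(C)[Si](Cl)(C(C)C)C(C)C
Why: Routine O-silylation of a phenol gives a bulky aryl silyl ether that tolerates the radical, organomagnesium, carbonate, hydride, chromium and alane steps that follow and is removable with fluoride.

Step 6
Reactants: 11 (4-bromo-3-methylphenoxy)triisopropylsilane
Product: 12 [4-bromo-3-(bromomethyl)phenoxy]triisopropylsilane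
Conditions: NBS (1.05 equiv), AIBN (5 mol%), PhCF3, 85 °C
Reagents that add atoms: N-bromosuccinimide, O=C1CCC(=O)N1Br
Why: Wohl–Ziegler radical bromination takes place at the only benzylic position, and the non-polar medium with radical initiation disfavours electrophilic ring bromination of the silyl-protected arene.

Step 7
Reactants: 12 [4-bromo-3-(bromomethyl)phenoxy]triisopropylsilane; 13 methyl (R)-2-methyloxirane-2-carboxylate
Product: 15 methyl (R)-4-{2-bromo-5-[(triisopropylsilyl)oxy]phenyl}-2-hydroxy-2-methylbutanoate, via benzylic Grignard reagent 14 (not isolated)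
Conditions: Mg, Et2O, 0 °C; then 13, CuI (10 mol%), THF, –40 → –20 °C; aq. NH4Cl
Reagents that add atoms: none
Why: Magnesium inserts into the benzylic C–Br bond far faster than into the aryl C–Br bond, and copper-catalysed SN2 opening of the glycidate at its unsubstituted CH2 (the known benzyl Grignard/glycidic ester route to 2-hydroxy-4-arylbutanoates) outruns ester addition at low temperature, so the quaternary stereocentre is not touched and the R configuration of 13 is carried into 15.

Step 8
Reactants: 15 methyl (R)-4-{2-bromo-5-[(triisopropylsilyl)oxy]phenyl}-2-hydroxy-2-methylbutanoate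
Product: 16 methyl (R)-2-methyl-6-[(triisopropylsilyl)oxy]chromane-2-carboxylate
Conditions: Pd(OAc)2 (3 mol%), 2-(di-tert-butylphosphino)-1,1'-binaphthyl (4 mol%), Cs2CO3 (1.5 equiv), toluene, 80 °C
Reagents that add atoms: none
Why: Palladium-catalysed intramolecular C–O coupling (Buchwald–Hartwig etherification) of a tertiary alcohol, which has no hydrogen on the carbinol carbon for β-hydride elimination, with the ortho-disposed aryl bromide closes the six-membered chroman, and since only the O–aryl bond is made the stereocentre is retained.

Step 9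
Reactants: 16 methyl (R)-2-methyl-6-[(triisopropylsilyl)oxy]chromane-2-carboxylate
Product: 17 (R)-2-methyl-6-[(triisopropylsilyl)oxy]chromane-2-carbaldehyde
Conditions: i-Bu2AlH (1.1 equiv), CH2Cl2, –78 °C; aq. potassium sodium tartrate (KNaC4H4O6)
Reagents that add atoms: none
Why: Partial ester reduction stops at the aldehyde because the α-aryloxy group stabilises the tetrahedral aluminium hemiacetal until work-up, and the product has no α-hydrogen and cannot epimerise.

Step 10
Reactants: 17 (R)-2-methyl-6-[(triisopropylsilyl)oxy]chromane-2-carbaldehyde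
Product: 18 (R)-{[2-((E)-2-iodoethenyl)-2-methylchroman-6-yl]oxy}triisopropylsilane
Conditions: CrCl2 (6 equiv), CHI3 (2 equiv), THF–1,4-dioxane (1:6), 0 °C → rt
Reagents that add atoms: iodoform, IC(I)I
Why: Takai olefination (addition of the geminal dichromium species from CHI3 and divalent chromium to the aldehyde, then elimination) gives the (E)-vinyl iodide, the E preference being reinforced by the bulky quaternary α-carbon, and the stereocentre is not involved.

Step 11
Reactants: 9 2-(but-3-yn-1-yl)-1,3,3-trimethylcyclohex-1-ene; 18 (R)-{[2-((E)-2-iodoethenyl)-2-methylchroman-6-yl]oxy}triisopropylsilane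
Product: 20 (R)-triisopropyl({2-methyl-2-[(1E,3E)-4-methyl-6-(2,6,6-trimethylcyclohex-1-en-1-yl)hexa-1,3-dien-1-yl]chroman-6-yl}oxy)silane, via alkenylalane 19 (not isolated)
Conditions: 9 (1.3 equiv), Me3Al (2.6 equiv), Cp2ZrCl2 (0.25 equiv), CH2Cl2, 0 °C → rt; then 18, Pd(PPh3)4 (5 mol%), ZnCl2 (1 equiv), THF, rt
Reagents that add atoms: trimethylaluminium, C[Al](C)C
Why: Zirconium-catalysed syn-carboalumination (Negishi carboalumination) places Me on the internal and Al on the terminal alkyne carbon to give the (E)-alkenylalane, which cross-couples with the vinyl iodide under Pd(PPh3)4/ZnCl2 (Negishi coupling) with retention at both partners to give the (E,E)-diene, leaving the ring alkene, the silyl ether and the stereocentre untouched.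

Step 12
Reactants: 20 (R)-triisopropyl({2-methyl-2-[(1E,3E)-4-methyl-6-(2,6,6-trimethylcyclohex-1-en-1-yl)hexa-1,3-dien-1-yl]chroman-6-yl}oxy)silane
Product: 21 (R)-2-methyl-2-[(1E,3E)-4-methyl-6-(2,6,6-trimethylcyclohex-1-en-1-yl)hexa-1,3-dien-1-yl]chroman-6-ol
Conditions: Bu4NF (1.1 equiv), degassed THF, 0 °C; aq. NH4Cl
Reagents that add atoms: none
Why: Fluoride cleaves the aryl Si–O bond under non-acidic, non-oxidising conditions that should leave the acid-sensitive tertiary allylic aryl ether, the diene geometry and the stereocentre intact.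

Compound list
1 | 2,4-dimethylpenta-2,3-diene (tetramethylallene) | CC(C)=C=C(C)C | starting material
2 | but-3-en-2-one (methyl vinyl ketone) | CC(=O)C=C | starting material
3 | 6-methyl-5-(propan-2-ylidene)hept-6-en-2-one | CC(=O)CCC(=C(C)C)C(C)=C | intermediate
4 | prop-2-enal (acrolein) | C=CC=O | starting material
5 | (±)-2,2,4-trimethyl-3-(3-oxobutyl)cyclohex-3-ene-1-carbaldehyde | CC(=O)CCC1=C(C)CCC(C=O)C1(C)C | intermediate
6 | 4-(2,6,6-trimethylcyclohex-1-en-1-yl)butan-2-one | CC(=O)CCC1=C(C)CCCC1(C)C | intermediate
7 | lithium 4-(2,6,6-trimethylcyclohex-1-en-1-yl)but-1-en-2-olate (not isolated) | [Li]OC(=C)CCC1=C(C)CCCC1(C)C | intermediate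
8 | diethyl 4-(2,6,6-trimethylcyclohex-1-en-1-yl)but-1-en-2-yl phosphate (not isolated) | C=C(CCC1=C(C)CCCC1(C)C)OP(=O)(OCC)OCC | intermediate
9 | 2-(but-3-yn-1-yl)-1,3,3-trimethylcyclohex-1-ene | C#CCCC1=C(C)CCCC1(C)C | intermediate
10 | 4-bromo-3-methylphenol | Cc1cc(O)ccc1Br | starting material
11 | (4-bromo-3-methylphenoxy)triisopropylsilane | Cc1cc(O[Si](C(C)C)(C(C)C)C(C)C)ccc1Br | intermediate
12 | [4-bromo-3-(bromomethyl)phenoxy]triisopropylsilane | BrCc1cc(O[Si](C(C)C)(C(C)C)C(C)C)ccc1Br | intermediate
13 | methyl (R)-2-methyloxirane-2-carboxylate | C[C@@]1(CO1)C(=O)OC | starting material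
14 | {2-bromo-5-[(triisopropylsilyl)oxy]benzyl}magnesium bromide (not isolated) | Br[Mg]Cc1cc(O[Si](C(C)C)(C(C)C)C(C)C)ccc1Br | intermediate
15 | methyl (R)-4-{2-bromo-5-[(triisopropylsilyl)oxy]phenyl}-2-hydroxy-2-methylbutanoate | COC(=O)[C@](C)(O)CCc1cc(O[Si](C(C)C)(C(C)C)C(C)C)ccc1Br | intermediate
16 | methyl (R)-2-methyl-6-[(triisopropylsilyl)oxy]chromane-2-carboxylate | COC(=O)[C@@]1(C)CCc2cc(O[Si](C(C)C)(C(C)C)C(C)C)ccc2O1 | intermediate
17 | (R)-2-methyl-6-[(triisopropylsilyl)oxy]chromane-2-carbaldehyde | O=C[C@@]1(C)CCc2cc(O[Si](C(C)C)(C(C)C)C(C)C)ccc2O1 | intermediate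
18 | (R)-{[2-((E)-2-iodoethenyl)-2-methylchroman-6-yl]oxy}triisopropylsilane | I/C=C/[C@@]1(C)CCc2cc(O[Si](C(C)C)(C(C)C)C(C)C)ccc2O1 | intermediate
19 | (E)-dimethyl[2-methyl-4-(2,6,6-trimethylcyclohex-1-en-1-yl)but-1-en-1-yl]alane (not isolated) | C[Al](C)/C=C(\C)CCC1=C(C)CCCC1(C)C | intermediate
20 | (R)-triisopropyl({2-methyl-2-[(1E,3E)-4-methyl-6-(2,6,6-trimethylcyclohex-1-en-1-yl)hexa-1,3-dien-1-yl]chroman-6-yl}oxy)silane | CC1=C(CC/C(C)=C/C=C/[C@@]2(C)CCc3cc(O[Si](C(C)C)(C(C)C)C(C)C)ccc3O2)C(C)(C)CCC1 | intermediate
21 | (R)-2-methyl-2-[(1E,3E)-4-methyl-6-(2,6,6-trimethylcyclohex-1-en-1-yl)hexa-1,3-dien-1-yl]chroman-6-ol | CC1=C(CC/C(C)=C/C=C/[C@@]2(C)CCc3cc(O)ccc3O2)C(C)(C)CCC1 | target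

Total step count: 12. Longest linear sequence: 8 steps (10 to 21 through steps 5–12); the ring A branch runs 6 steps (steps 1–4, 11 and 12).

Steps most likely to fail

Step 2. The hindered diene may reach the s-cis geometry too slowly, so that Lewis-acid-induced oligomerisation of acrolein, closure of the zwitterion through oxygen, or Prins-type attack of the diene on its own complexed ketone overtakes cycloaddition. The fallback sets out from 3 and uses no Lewis acid: commercial phenyl vinyl sulfone is added thermally (toluene, sealed tube, 150 °C, or 12 kbar in CH2Cl2) as a neutral ethylene equivalent, forming the same two ring bonds and giving 4-[2,6,6-trimethyl-5-(phenylsulfonyl)cyclohex-1-en-1-yl]butan-2-one F1. Reductive desulfonylation of F1 with sodium amalgam (6% Na/Hg, Na2HPO4, MeOH, –20 °C) returns to 6, so step 3 is no longer needed.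

Step 1. The polar ene pathway may divert to [2+2] closure or to ring closure through the enolate oxygen, or the product diene may be consumed by a second enone. The fallback sets out from 2 and returns at 3, with commercial mesityl oxide (4-methylpent-3-en-2-one) in place of 1. Bromine addition gives 3,4-dibromo-4-methylpentan-2-one F2, and Et3N removes HBr to give 3-bromo-4-methylpent-3-en-2-one F3. Wittig methylenation (Ph3P=CH2, THF) gives 3-bromo-2,4-dimethylpenta-1,3-diene F4, and magnesium in THF gives (2,4-dimethylpenta-1,3-dien-3-yl)magnesium bromide F5. Copper-catalysed (CuBr·SMe2, 10 mol%, –40 °C) conjugate addition of F5 to methyl vinyl ketone 2 delivers dienone 3.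

Step 8. C–O reductive elimination from the palladium alkoxide of a hindered, ester-deactivated tertiary alcohol on an electron-rich aryl group may be slow, leaving hydrodebromination or intermolecular transesterification to take over. The fallback sets out from 12 and returns at 17, carrying the C2 substituent at the alcohol oxidation level so that an ordinary, more nucleophilic tertiary alkoxide undergoes the coupling. Commercial (S)-2-methylglycidol is benzylated (NaH, BnBr, THF) to (R)-2-[(benzyloxy)methyl]-2-methyloxirane F6, the descriptor changing only through the priority rules. Grignard reagent 14 from 12 opens F6 at CH2 (CuI cat., THF, –30 °C) to give (R)-1-(benzyloxy)-4-{2-bromo-5-[(triisopropylsilyl)oxy]phenyl}-2-methylbutan-2-ol F7. The same palladium-catalysed etherification closes (R)-{[2-[(benzyloxy)methyl]-2-methylchroman-6-yl]oxy}triisopropylsilane F8, and hydrogenolysis (H2, palladium on carbon, EtOAc) gives (R)-{2-methyl-6-[(triisopropylsilyl)oxy]chroman-2-yl}methanol F9. Swern oxidation ((COCl)2, DMSO, Et3N, –78 °C) of F9 gives aldehyde 17.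

Further compounds
F1 | step 2 | 4-[2,6,6-trimethyl-5-(phenylsulfonyl)cyclohex-1-en-1-yl]butan-2-one (racemic) | CC(=O)CCC1=C(C)CCC(S(=O)(=O)c2ccccc2)C1(C)C
F2 | step 1 | 3,4-dibromo-4-methylpentan-2-one | CC(=O)C(Br)C(C)(C)Br
F3 | step 1 | 3-bromo-4-methylpent-3-en-2-one | CC(=O)C(Br)=C(C)C
F4 | step 1 | 3-bromo-2,4-dimethylpenta-1,3-diene | CC(=C)C(Br)=C(C)C
F5 | step 1 | (2,4-dimethylpenta-1,3-dien-3-yl)magnesium bromide | CC(=C)C([Mg]Br)=C(C)C
F6 | step 8 | (R)-2-[(benzyloxy)methyl]-2-methyloxirane | C[C@]1(COCc2ccccc2)CO1
F7 | step 8 | (R)-1-(benzyloxy)-4-{2-bromo-5-[(triisopropylsilyl)oxy]phenyl}-2-methylbutan-2-ol | C[C@](O)(COCc1ccccc1)CCc1cc(O[Si](C(C)C)(C(C)C)C(C)C)ccc1Br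
F8 | step 8 | (R)-{[2-[(benzyloxy)methyl]-2-methylchroman-6-yl]oxy}triisopropylsilane | C[C@]1(COCc2ccccc2)CCc2cc(O[Si](C(C)C)(C(C)C)C(C)C)ccc2O1
F9 | step 8 | (R)-{2-methyl-6-[(triisopropylsilyl)oxy]chroman-2-yl}methanol | C[C@]1(CO)CCc2cc(O[Si](C(C)C)(C(C)C)C(C)C)ccc2O1
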